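**Convention.** Atom labels C1–C35 are the positions in the target SMILES string and are kept for every intermediate; a CIP descriptor quoted with such a label refers to that atom.

## Analysis of the target

The target holds two ring pairs joined by the C12–C13 ethylene bridge. Ring A is a 2,2-dimethyloxepan-3-one (O4, C2, C34, C33, C32, C30, C5), trans-fused at C5–C30 to cyclohexane ring B (C5–C8, C11, C30). Ring C is a cycloheptane (C14, C15, C18, C24, C25, C26, C28) carrying the C26–O27–C28 epoxide, cis-fused at C18–C24 to cyclopentane ring D. The ten stereocentres are 5R, 8S, 11R, 14R, 18R, 21R, 24R, 26S, 28R and 30R. In the AB half, H5 is anti to the angular methyl C31, the C8 hydroxyl is axial and syn to C31, and the C11 side chain is equatorial. In the CD half, H14, H18, H24 and the C21 hydroxyl share one face, while the C14 side chain and the epoxide oxygen share the other. The two stereoclusters are insulated by two methylene groups, so each half must be made enantiopure on its own. Sensitive groups are the trisubstituted epoxide (acid, Lewis acid), two tertiary alcohols (elimination) and the enolisable α-alkoxy ketone C34, which is therefore carried as a protected alcohol until the last step. The hard part is ring C: the quaternary C15 sits between the stereocentre C14 and the fusion carbon C18, and C18 and C24 need two cis carbon–carbon bonds on an unactivated alkene. The strategy rests on seeing ring C as the five-carbon run C15–C14–C28–C26–C25, stored in a 1-vinyl-2,2-dimethylcyclopropane, closed onto the fusion bond C18–C24, which is the alkene of a cyclopentene.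

## Retrosynthetic reasoning

**C34 oxidation level (29 from 28 from 27).** The ring A ketone is unmasked last by oxidising the only secondary alcohol of triol 28. Triol 28 comes from bis-silyl ether 27 by fluoride. Nothing in the endgame then has to tolerate a second enolisable ketone.

**C8–C9 (27 from 26).** The C8 carbinol is cut to ketone 26 and a methyl nucleophile. The axial methyl C31, 1,3 to C8, blocks axial attack, so the forward addition must be equatorial and gives the axial hydroxyl the target needs.

**C11–C12 (26 from 25 from 23 from 22 + 15).** The bridge is cut next to ring B because the two halves do not influence each other's stereochemistry and both partners are then easy to make. Forward, enone 22 is enolised at C11 only, since its C6=C7 bond blocks C7. It is added to epoxy aldehyde 15, the aldol 23 is dehydrated to dienone 25, and hydrogenation sets C11 by delivering hydrogen opposite the angular methyl while also removing the blocking alkene.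

**Epoxide O27 (15 from 14 from 13).** The epoxide is placed before the union, while the side chain on C14 still ends in a free primary hydroxyl (13). That hydroxyl can carry a vanadium peroxide to the alkene face on which the chain sits, which is the face the target requires and which a reagent acting only through sterics would be expected to avoid. Oxidation of 14 gives 15.

**Ring C: C15–C18 and C24–C25 (13 from 12 from 3 + 11).** Both bonds from ring C to the fusion carbons are cut at once. This returns cyclopentene 3, which already holds C21, and vinylcyclopropane 11, which holds C14 and the gem-dimethyl carbon. The forward step must open the cyclopropane bond C28–C15, add the five-carbon unit across the alkene of 3 suprafacially and anti to the silyl ether, and leave the C26=C28 alkene. No other two-bond disconnection of ring C keeps every remaining stereocentre in a small, separately accessible fragment.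

**Ring D (3 from 2 from 1).** Cyclopentenol 2 is the ring-closing metathesis product of (R)-linalool 1, whose carbinol carbon becomes C21; silylation gives 3.

**Vinylcyclopropane (11 from 10 from 9 from 8 from 7 from 6 from 4 + 5).** The vinyl group of 11 is traced to methyl ketone 9 through enol triflate 10, because C28 is quaternary and the ketone can enolise only one way. Ketone 9 comes from carbinol 8, and the cyclopropane of 8 from allylic alcohol 7 by hydroxyl-directed transfer of an isopropylidene unit from a zinc carbenoid. The carbinol centre of 7, set by reagent-controlled reduction of enone 6, controls C14 and C28 and is then erased. Enone 6 is the Wittig product of aldehyde 4 and ylide 5.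

**Rings A and B (22 from 21 from 20 from 18 from 17 from 16).** Enone 22 arises from ketone 21 by dehydrogenation, which can only go toward C6–C7 because C30 is quaternary. Silyl ether 21 comes from hydroxy ketone 20. In 20 the bonds O4–C2 and C11–C30 are cut together, leading back to diepoxy enol silane 18. This is made from diepoxide 17 and ultimately from (E)-geranylacetone 16, which contains all thirteen carbons in the right order.

## Alternatives that were turned down

**Alternative 1: ring B by ketyl–enoate closure (cut C8–C11).** SmI2 would reduce a C8 methyl ketone hung on a preformed oxepane to its ketyl, which adds 6-exo to C11 of an enoate; the cis hydroxy ester lactonises to tricyclic lactone A1.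
- For: C8 and C11 are set together in one well-precedented radical step, where the chosen route needs three steps (aldol, hydrogenation, methyl addition). On this point Alternative 1 is stronger.
- Against: the substrate is a monocyclic oxepane already carrying the C5/C30 relationship and the quaternary C30, which is the hard part of the AB half and is not addressed. In A1 the bridge ends at the lactone carbonyl C13, so the union would have to form C13–C14 at a carbon flanked by the quaternary C15 and by C28, and set C14 at the same time.
- Comparison: the chosen route fixes C14 in a small cyclopropane before ring C exists and joins the halves at the unhindered C11–C12 bond. Alternative 1 leaves rings C and D unsolved.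

**Alternative 2: ring D by ketyl–enone coupling (cut C21–C24).** SmI2 would couple a C21 methyl ketone with the β-carbon C24 of a cyclohexenone in a 5-exo closure, giving cis-hydrindanone A2 with the C21 carbinol.
- For: cis fusion and the C21 configuration follow from a known, reliably selective cyclisation. Every step is known chemistry, which the chosen key step is not.
- Against: A2 has ring C as a six-membered ketone. It still needs a regioselective one-carbon ring expansion, introduction of the C29 methyl and of the C26=C28 alkene, and an enantioselective entry to C18 and C14 in the cyclisation substrate.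
- Comparison: several linear steps would follow A2 before the stage of 12 is reached. The chosen cycloaddition forms ring C, both fusion centres and the alkene in one step from two enantiopure pieces made in eight steps in total, at the price of an untested reaction.

**Alternative 3: rings A and B by an allylsilane-terminated epoxonium cascade (cut O4–C2 and C11–C30).** A silyl triflate would open the terminal epoxide of a diepoxide, the internal epoxide oxygen attacks C2, and a trisubstituted allylsilane opens the epoxonium ion at C30, giving A3 with the C11 side chain and an exocyclic C8 methylene.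
- For: on rings A and B this is as strong as the chosen route, which uses the simplest member of the same reaction class (step 15). It is stronger in that C11 is set in the cascade.
- Against: it needs a geometrically pure trisubstituted allylsilane. The exocyclic alkene must still be turned into the C8 methyl carbinol with facial control. The CD half would have to be attached through an sp3–sp3 bond C12–C13. Rings C and D are not addressed.
- Comparison: the chosen strategy accepts two more steps on ring B in exchange for a direct answer to ring C, which Alternative 3 leaves open.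

Key step: step 9

Remark: (E)-geranylacetone of high isomeric purity, ylide 5, and freshly made 2,2-diiodopropane (from acetone hydrazone and iodine) are assumed to be at hand.

## Route

Step 1
Reactants: 1 (R)-linalool
Product: 2 (R)-1-methylcyclopent-2-en-1-ol
Conditions: second-generation Grubbs catalyst (H2IMes)(PCy3)Cl2Ru=CHPh (1 mol %), CH2Cl2, 40 °C
Reagents that add atoms: none
Why: Ring-closing metathesis between the vinyl group and the trisubstituted alkene expels a volatile C4 alkene and leaves the carbinol carbon (future C21) untouched, so its R configuration comes from the chiral pool.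

Step 2
Reactants: 2 (R)-1-methylcyclopent-2-en-1-ol
Product: 3 cyclopentenyl silyl ether
Conditions: TBSOTf, 2,6-lutidine, CH2Cl2, −78 → 0 °C
Reagents that add atoms: tert-butyldimethylsilyl trifluoromethanesulfonate, CC(C)(C)[Si](C)(C)OS(=O)(=O)C(F)(F)F
Why: A silyl triflate with a hindered pyridine base silylates the tertiary allylic alcohol without ionising it; the bulky ether later shields one face of the ring alkene.

Step 3
Reactants: 4 3-(benzyloxy)propanal; 5 3-(triphenylphosphoranylidene)butan-2-one
Product: 6 (E)-6-(benzyloxy)-3-methylhex-3-en-2-one
Conditions: toluene, 90 °C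
Reagents that add atoms: none
Why: Wittig olefination with a stabilised α-branched keto ylide gives the E trisubstituted enone, and the salt-free ylide is mild enough not to eliminate the β-benzyloxy group.

Step 4
Reactants: 6 (E)-6-(benzyloxy)-3-methylhex-3-en-2-one
Product: 7 (2R,3E)-6-(benzyloxy)-3-methylhex-3-en-2-ol
Conditions: (S)-2-methyl-CBS-oxazaborolidine (20 mol %), BH3·SMe2, THF, −30 °C
Reagents that add atoms: none
Why: Corey–Bakshi–Shibata reduction; the α-branched alkenyl group is the large substituent, so the (S)-oxazaborolidine gives the R carbinol, the one stereocentre used to control the cyclopropane.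

Step 5
Reactants: 7 (2R,3E)-6-(benzyloxy)-3-methylhex-3-en-2-ol
Product: 8 cyclopropyl carbinol
Conditions: Et2Zn, 2,2-diiodopropane, CH2Cl2, −10 °C → rt
Reagents that add atoms: 2,2-diiodopropane, CC(C)(I)I
Why: Simmons–Smith-type cyclopropanation with the isopropylidene zinc carbenoid, delivered by the zinc alkoxide to the alkene face syn to oxygen in the rotamer that minimises allylic strain (carbinol hydrogen eclipsing the alkene). The addition is stereospecific, so the E geometry places the carbinol carbon trans to the side chain and gives C14 R and C28 S.

Step 6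
Reactants: 8 cyclopropyl carbinol
Product: 9 cyclopropyl methyl ketone
Conditions: Dess–Martin periodinane, NaHCO3, CH2Cl2, rt
Reagents that add atoms: none
Why: Dess–Martin oxidation under buffered, non-acidic conditions spares the cyclopropane; the carbinol centre has done its work and is erased.

Step 7
Reactants: 9 cyclopropyl methyl ketone
Product: 10 enol triflate
Conditions: KN(SiMe3)2, THF, −78 °C; then PhNTf2
Reagents that add atoms: N-phenylbis(trifluoromethanesulfonimide), O=S(=O)(N(c1ccccc1)S(=O)(=O)C(F)(F)F)C(F)(F)F
Why: C28 is quaternary, so the amide base can enolise only toward the methyl group; O-triflation of that enolate gives the 1-cyclopropylvinyl triflate.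

Step 8
Reactants: 10 enol triflate
Product: 11 vinylcyclopropane
Conditions: Pd(OAc)2 (5 mol %), PPh3, HCO2H, Bu3N, DMF, 60 °C
Reagents that add atoms: none
Why: Palladium-catalysed formate reduction of a vinyl triflate (oxidative addition to zerovalent palladium, formate exchange, loss of CO2, reductive elimination) replaces the triflate by hydrogen at a temperature the strained ring tolerates.

Step 9
Reactants: 3 cyclopentenyl silyl ether; 11 vinylcyclopropane
Product: 12 cis-hydroazulene benzyl ether
Conditions: [Rh(CO)2Cl]2 (5 mol %), 3 (3 equiv), 1,2-dichloroethane, 80 °C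
Reagents that add atoms: none
Why: Proposed new method: monovalent rhodium binds the vinyl group of 11 and inserts into the adjacent, most substituted cyclopropane bond C28–C15, giving a rhodacycle with an η3-allyl terminus (C25–C26–C28) and a Rh–C15 bond; the alkene of 3 inserts between rhodium and C25 (forming C24–C25 and Rh–C18), and reductive elimination from trivalent rhodium forms C15–C18 while the allyl unit collapses to the C26=C28 alkene. The closest known reaction type is the rhodium-catalysed (5+2) cycloaddition of 1-substituted vinylcyclopropanes with alkynes and allenes (intermolecular) and with tethered alkenes (intramolecular); neither an intermolecular unactivated cyclic alkene nor ring opening toward a gem-dimethyl carbon has been shown. Ring C is closed by a two-bond intermolecular annulation whose last bond is made by reductive elimination from an eight-membered rhodacycle. C18 and C24 are created together: suprafacial addition gives the cis fusion, and approach anti to the C21 silyl ether gives both as R, while C14 is a spectator cyclopropane carbon and keeps its configuration (its descriptor reads S in 12 only because the priorities change). Orientation is set at insertion, where rhodium takes C18, away from the quaternary C21, and the slim CH2 terminus C25 bonds to the more hindered C24. Opening toward C15 and not C14 is supported by the weakness of the fully substituted C28–C15 bond and by the ground-state shape of 11: with the vinyl group cis to H14, the s-cis rotamer that aligns C28–C15 with the π system is free of strain, whereas the rotamer needed for C28–C14 cleavage pushes C25 against the cis methyl on C15. The C28 methyl favours the reactive s-cis rotamer as other 1-substituents do, and the small carbonyl ligands leave room for a tertiary alkyl–rhodium bond.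

Step 10
Reactants: 12 cis-hydroazulene benzyl ether
Product: 13 hydroazulene alcohol
Conditions: lithium 4,4′-di-tert-butylbiphenylide, THF, −78 °C
Reagents that add atoms: none
Why: Single-electron reduction by the arene radical anion cleaves the benzylic C–O bond at low temperature and, unlike hydrogenolysis, leaves the trisubstituted alkene and the tertiary silyl ether alone.

Step 11
Reactants: 13 hydroazulene alcohol
Product: 14 epoxy alcohol
Conditions: VO(acac)2 (5 mol %), t-BuOOH, 2,6-lutidine, toluene, 0 °C → rt
Reagents that add atoms: tert-butyl hydroperoxide, CC(C)(C)OO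
Why: Vanadium-catalysed hydroxyl-directed epoxidation; the bishomoallylic alkoxide bound to vanadium delivers the peroxide oxygen to the alkene face on which the side chain sits, setting C26 S and C28 R. The base buffer is there to suppress opening of the epoxy alcohol.

Step 12
Reactants: 14 epoxy alcohol
Product: 15 epoxy aldehyde
Conditions: Dess–Martin periodinane, NaHCO3, CH2Cl2, 0 °C → rt
Reagents that add atoms: none
Why: Buffered Dess–Martin oxidation gives the aldehyde without touching the epoxide or the silyl ether.

Step 13
Reactants: 16 (E)-geranylacetone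
Product: 17 diepoxy ketone
Conditions: D-fructose-derived Shi ketone (0.6 equiv), KHSO5 (Oxone), K2CO3, Bu4NHSO4, MeCN/CH2(OMe)2/aqueous Na2B4O7 buffer, 0 °C
Reagents that add atoms: potassium peroxymonosulfate, [K+].[O-]S(=O)(=O)OO
Why: Shi epoxidation; the chiral dioxirane attacks both trisubstituted alkenes from the same enantioface through spiro transition states, giving the 5R,6R and 9R epoxides, and the basic buffer suppresses Baeyer–Villiger oxidation of the ketone.

Step 14
Reactants: 17 diepoxy ketone
Product: 18 diepoxy enol silane
Conditions: LiN(iPr)2, THF, −78 °C; then TBSCl, HMPA, −78 → 0 °C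
Reagents that add atoms: tert-butyldimethylsilyl chloride, CC(C)(C)[Si](C)(C)Cl
Why: Kinetic deprotonation of the methyl ketone at the methyl group and O-silylation give the terminal enol silane; the epoxides tolerate the amide base at −78 °C.

Step 15
Reactants: 18 diepoxy enol silane
Product: 20 bicyclic hydroxy ketone, via trimethylsilyl ether 19 (not isolated)
Conditions: Me3SiOTf, 2,6-di-tert-butyl-4-methylpyridine, CH2Cl2, −78 °C; then K2CO3, MeOH, 0 °C
Reagents that add atoms: none
Why: Silyl-triflate-triggered epoxide-opening cascade: the silylated terminal epoxide is opened at its tertiary carbon C2 by the oxygen of the internal epoxide (O4–C2, oxepane), and the epoxonium ion is opened at tertiary C30 with inversion by the enol silane carbon C11 (six-membered ring B). The E alkene geometry of 16 thereby becomes the trans fusion with C5 R and C30 R, and methanolysis removes the trimethylsilyl group.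

Step 16
Reactants: 20 bicyclic hydroxy ketone
Product: 21 bicyclic ketone silyl ether
Conditions: TBSOTf, 2,6-lutidine, CH2Cl2, −78 → 0 °C
Reagents that add atoms: tert-butyldimethylsilyl trifluoromethanesulfonate, CC(C)(C)[Si](C)(C)OS(=O)(=O)C(F)(F)F
Why: Silyl triflate silylation of the hindered secondary alcohol at low temperature, where the ketone is not enolised.

Step 17
Reactants: 21 bicyclic ketone silyl ether
Product: 22 bicyclic enone
Conditions: 2-iodoxybenzoic acid (IBX), DMSO/toluene, 70 °C
Reagents that add atoms: none
Why: Hypervalent-iodine dehydrogenation of the ketone through its enol; only the C7 side has a β-hydrogen because C30 is quaternary, so a single enone (C6=C7) can form.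

Step 18
Reactants: 22 bicyclic enone; 15 epoxy aldehyde
Product: 23 aldol adduct
Conditions: LiN(iPr)2, THF, −78 °C; then 15, −78 °C; NH4Cl work-up
Reagents that add atoms: none
Why: The C6=C7 bond blocks C7, so the amide base deprotonates only C11, and the cross-conjugated lithium enolate adds to the aldehyde in a directed aldol reaction faster than it exchanges protons with it; the new centres at C11 and C12 are transient.

Step 19
Reactants: 23 aldol adduct
Product: 25 dienone, via C12 mesylate 24 (not isolated)
Conditions: MsCl, Et3N, CH2Cl2, 0 °C; then DBU, rt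
Reagents that add atoms: none
Why: Mesylation and base-induced E1cB elimination give the exocyclic enone; either alkene geometry serves because it is lost in the next step.

Step 20
Reactants: 25 dienone
Product: 26 saturated ketone
Conditions: H2 (1 atm), Pd on carbon, EtOAc, rt
Reagents that add atoms: none
Why: Heterogeneous hydrogenation saturates both conjugated alkenes; hydrogen reaches C11 from the face opposite the axial angular methyl C31 on the neighbouring C30, which leaves the side chain equatorial (C11 R). The isolated epoxide and the silyl ethers are not reduced.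

Step 21
Reactants: 26 saturated ketone
Product: 27 tertiary alcohol
Conditions: MeLi, CeCl3, THF, −78 °C
Reagents that add atoms: methyllithium, [Li]C
Why: Organocerium 1,2-addition suppresses enolisation of the hindered ketone and spares the epoxide; axial attack is blocked by the 1,3-related axial methyl C31, so the methyl group enters equatorially and the hydroxyl ends axial (C8 S).

Step 22
Reactants: 27 tertiary alcohol
Product: 28 triol
Conditions: Bu4NF, THF, 50 °C
Reagents that add atoms: none
Why: Fluoride cleaves both silyl ethers, the tertiary one needing warmth; the epoxide is inert to fluoride in THF, and the C21 alkoxide cannot reach it without forming a trans-fused bicycle.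

Step 23
Reactants: 28 triol
Product: 29 target CNP0259752.1
Conditions: Dess–Martin periodinane, NaHCO3, CH2Cl2, rt
Reagents that add atoms: none
Why: Dess–Martin oxidation of the only secondary alcohol (C34) leaves the two tertiary alcohols and the epoxide untouched and unveils the enolisable α-alkoxy ketone last.

## Compound list

1 | (R)-linalool, (3R)-3,7-dimethylocta-1,6-dien-3-ol | CC(C)=CCC[C@](C)(C=C)O | starting material
2 | (R)-1-methylcyclopent-2-en-1-ol | C[C@]1(O)C=CCC1 | intermediate
3 | cyclopentenyl silyl ether, tert-butyl(dimethyl){[(1R)-1-methylcyclopent-2-en-1-yl]oxy}silane | C[C@]1(O[Si](C)(C)C(C)(C)C)C=CCC1 | intermediate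
4 | 3-(benzyloxy)propanal | O=CCCOCc1ccccc1 | starting material
5 | 3-(triphenylphosphoranylidene)butan-2-one | CC(=O)C(C)=P(c1ccccc1)(c1ccccc1)c1ccccc1 | starting material
6 | (E)-6-(benzyloxy)-3-methylhex-3-en-2-one | CC(=O)/C(C)=C/CCOCc1ccccc1 | intermediate
7 | (2R,3E)-6-(benzyloxy)-3-methylhex-3-en-2-ol | C[C@@H](O)/C(C)=C/CCOCc1ccccc1 | intermediate
8 | cyclopropyl carbinol, (1R)-1-{(1S,3R)-3-[2-(benzyloxy)ethyl]-1,2,2-trimethylcyclopropyl}ethan-1-ol | c1ccccc1COCC[C@@H]1C(C)(C)[C@@]1(C)[C@@H](C)O | intermediate
9 | cyclopropyl methyl ketone, 1-{(1S,3R)-3-[2-(benzyloxy)ethyl]-1,2,2-trimethylcyclopropyl}ethan-1-one | c1ccccc1COCC[C@@H]1C(C)(C)[C@@]1(C)C(C)=O | intermediate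
10 | enol triflate, 1-{(1S,3R)-3-[2-(benzyloxy)ethyl]-1,2,2-trimethylcyclopropyl}ethenyl trifluoromethanesulfonate | c1ccccc1COCC[C@@H]1C(C)(C)[C@@]1(C)C(=C)OS(=O)(=O)C(F)(F)F | intermediate
11 | vinylcyclopropane, ({2-[(1R,2S)-2-ethenyl-2,3,3-trimethylcyclopropyl]ethoxy}methyl)benzene (vinyl trans to the side chain) | c1ccccc1COCC[C@@H]1C(C)(C)[C@@]1(C)C=C | intermediate
12 | cis-hydroazulene benzyl ether, {[(1R,3aR,5S,8aR)-5-[2-(benzyloxy)ethyl]-1,4,4,6-tetramethyl-1,2,3,3a,4,5,8,8a-octahydroazulen-1-yl]oxy}(tert-butyl)dimethylsilane (C14 S, C18 R, C21 R, C24 R) | c1ccccc1COCC[C@@H]2C(C)(C)[C@@H]3CC[C@@](C)(O[Si](C)(C)C(C)(C)C)[C@@H]3CC=C2C | intermediate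
13 | hydroazulene alcohol, 2-[(1R,3aR,5S,8aR)-1-{[tert-butyl(dimethyl)silyl]oxy}-1,4,4,6-tetramethyl-1,2,3,3a,4,5,8,8a-octahydroazulen-5-yl]ethan-1-ol | OCC[C@@H]1C(C)(C)[C@@H]2CC[C@@](C)(O[Si](C)(C)C(C)(C)C)[C@@H]2CC=C1C | intermediate
14 | epoxy alcohol, 13 with the C26=C28 alkene turned into the epoxide on the face of the hydroxyethyl chain (C14 R, C18 R, C21 R, C24 R, C26 S, C28 R) | OCC[C@@H]3C(C)(C)[C@@H]4CC[C@@](C)(O[Si](C)(C)C(C)(C)C)[C@@H]4C[C@@H]4O[C@@]43C | intermediate
15 | epoxy aldehyde, the C12 aldehyde of 14 (same descriptors) | O=CC[C@@H]3C(C)(C)[C@@H]4CC[C@@](C)(O[Si](C)(C)C(C)(C)C)[C@@H]4C[C@@H]4O[C@@]43C | intermediate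
16 | (E)-geranylacetone, (5E)-6,10-dimethylundeca-5,9-dien-2-one | CC(C)=CCC/C(C)=C/CCC(C)=O | starting material
17 | diepoxy ketone, (5R,6R,9R)-5,6:9,10-diepoxy-6,10-dimethylundecan-2-one | CC(=O)CC[C@H]1O[C@]1(C)CC[C@H]1OC1(C)C | intermediate
18 | diepoxy enol silane, tert-butyl{[(5R,6R,9R)-5,6:9,10-diepoxy-6,10-dimethylundec-1-en-2-yl]oxy}dimethylsilane | C=C(O[Si](C)(C)C(C)(C)C)CC[C@H]1O[C@]1(C)CC[C@H]1OC1(C)C | intermediate
19 | trimethylsilyl ether of 20, (3R,5aR,9aR)-2,2,5a-trimethyl-3-[(trimethylsilyl)oxy]octahydro-1-benzoxepin-7(2H)-one | CC1(C)O[C@@H]2CCC(=O)C[C@@]2(C)CC[C@H]1O[Si](C)(C)C | intermediate (not isolated)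
20 | bicyclic hydroxy ketone, (3R,5aR,9aR)-3-hydroxy-2,2,5a-trimethyloctahydro-1-benzoxepin-7(2H)-one (trans-fused) | CC1(C)O[C@@H]2CCC(=O)C[C@@]2(C)CC[C@H]1O | intermediate
21 | bicyclic ketone silyl ether, (3R,5aR,9aR)-3-{[tert-butyl(dimethyl)silyl]oxy}-2,2,5a-trimethyloctahydro-1-benzoxepin-7(2H)-one | CC1(C)O[C@@H]2CCC(=O)C[C@@]2(C)CC[C@H]1O[Si](C)(C)C(C)(C)C | intermediate
22 | bicyclic enone, (3R,5aR,9aR)-3-{[tert-butyl(dimethyl)silyl]oxy}-2,2,5a-trimethyl-3,4,5,5a,6,9a-hexahydro-1-benzoxepin-7(2H)-one (C6=C7 in target labels) | CC1(C)O[C@@H]2C=CC(=O)C[C@@]2(C)CC[C@H]1O[Si](C)(C)C(C)(C)C | intermediate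
23 | aldol adduct, C11–C12 bond formed, C12 carbinol epimers, C11 side chain drawn trans to C31 | CC1(C)O[C@@H]2C=CC(=O)[C@@H](C(O)C[C@@H]3C(C)(C)[C@@H]4CC[C@@](C)(O[Si](C)(C)C(C)(C)C)[C@@H]4C[C@@H]4O[C@@]43C)[C@@]2(C)CC[C@H]1O[Si](C)(C)C(C)(C)C | intermediate
24 | C12 mesylate of 23 | CC1(C)O[C@@H]2C=CC(=O)[C@@H](C(OS(C)(=O)=O)C[C@@H]3C(C)(C)[C@@H]4CC[C@@](C)(O[Si](C)(C)C(C)(C)C)[C@@H]4C[C@@H]4O[C@@]43C)[C@@]2(C)CC[C@H]1O[Si](C)(C)C(C)(C)C | intermediate (not isolated)
25 | dienone, C6=C7 and exocyclic C11=C12 (drawn E) conjugated to the C8 ketone | CC1(C)O[C@@H]2C=CC(=O)/C(=C/C[C@@H]3C(C)(C)[C@@H]4CC[C@@](C)(O[Si](C)(C)C(C)(C)C)[C@@H]4C[C@@H]4O[C@@]43C)[C@@]2(C)CC[C@H]1O[Si](C)(C)C(C)(C)C | intermediate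
26 | saturated ketone, C8 ketone with C11 R, bis-silyl ether, epoxide in place | CC1(C)O[C@@H]2CCC(=O)[C@H](CC[C@@H]3C(C)(C)[C@@H]4CC[C@@](C)(O[Si](C)(C)C(C)(C)C)[C@@H]4C[C@@H]4O[C@@]43C)[C@@]2(C)CC[C@H]1O[Si](C)(C)C(C)(C)C | intermediate
27 | tertiary alcohol, C8 S methyl carbinol, bis-silyl ether | CC1(C)O[C@@H]2CC[C@](C)(O)[C@H](CC[C@@H]3C(C)(C)[C@@H]4CC[C@@](C)(O[Si](C)(C)C(C)(C)C)[C@@H]4C[C@@H]4O[C@@]43C)[C@@]2(C)CC[C@H]1O[Si](C)(C)C(C)(C)C | intermediate
28 | triol, the C34 R alcohol of the target | CC1(C)O[C@@H]2CC[C@](C)(O)[C@H](CC[C@@H]3C(C)(C)[C@@H]4CC[C@@](C)(O)[C@@H]4C[C@@H]4O[C@@]43C)[C@@]2(C)CC[C@H]1O | intermediate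
29 | target CNP0259752.1 (5R,8S,11R,14R,18R,21R,24R,26S,28R,30R) | CC1(C)O[C@@H]2CC[C@](C)(O)[C@H](CC[C@@H]3C(C)(C)[C@@H]4CC[C@@](C)(O)[C@@H]4C[C@@H]4O[C@@]43C)[C@@]2(C)CCC1=O | target

## Step count and least certain steps

Total step count: 23. Longest linear sequence: 16 steps, from 4 to 29 through steps 3–12 and 18–23.

**Step 9 (key step).** The cyclopropane may open toward C14 instead of C15, because in known cases rhodium avoids the ring carbon that carries a substituent cis to the vinyl group, and C15 always has one. That would give the regioisomeric cycloheptene. Alternatively, the hindered unactivated alkene may fail to insert, and the rhodacycle would drain away by β-hydride elimination to dienes. Facial selectivity between the methyl and silyloxy faces of 3 is a smaller worry.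

Fallback, known reactions only, about twelve steps, sets out from 3 and returns at 12:
- Allylic oxidation of 3 (Rh2(cap)4, dirhodium tetracaprolactamate, t-BuOOH) gives the cyclopentenone F1.
- Conjugate addition of vinylmagnesium bromide (CuBr·SMe2) anti to the silyloxy group, with the enolate trapped by acetone (ZnCl2), gives the aldol F2. Dehydration (SOCl2, pyridine) gives the isopropylidene ketone F3.
- Luche reduction (NaBH4, CeCl3) gives the allylic alcohol F4 (C19 epimers, separated). Esterification with 4-(benzyloxy)butanoic acid (DCC, DMAP) gives the ester F5. 9-BBN then H2O2/NaOH hydroborates only the vinyl group, giving the hydroxy ester F6.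
- Ireland–Claisen rearrangement (LiN(iPr)2, Me3SiCl, THF or THF/HMPA, enolate geometry paired with the C19 epimer through a chair transition state) forms C14–C15 and gives the hydroxy acid F7, which holds the quaternary C15, the C14 centre and a C18=C19 ring alkene.
- MeLi gives the methyl ketone F8, and Dess–Martin oxidation the keto aldehyde F9.
- Hydrogenation with [Ir(cod)(PCy3)(py)]PF6 from the face opposite the C24 side chain gives the saturated keto aldehyde F10 with C18 cis to C24.
- McMurry coupling (TiCl3, Zn–Cu, DME, reflux) of the C26 aldehyde with the C28 ketone closes ring C as the C26=C28 alkene and gives 12.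

**Step 5 (isopropylidene transfer).** The zinc carbenoid may decompose before it adds to the crowded trisubstituted alkene, leaving 7 unchanged; forming three contiguous substituted ring carbons is demanding. Fallback, sets out from 7 and returns at 8: hydroxyl-assisted dibromocarbene addition (CHBr3, 50% NaOH, BnEt3NCl) gives the gem-dibromocyclopropyl carbinol F11, separated from its diastereomer. Both bromines are then exchanged for methyl groups with excess Me2CuLi followed by MeI.

**Step 15 (epoxide-opening cascade).** The enol silane may be lost by silyl transfer before it attacks, or the internal epoxide oxygen may open the terminal epoxide at the secondary carbon, giving a tetrahydropyran instead of the oxepane. Fallback, sets out from 17 and returns at 20, using a carbon-bound silane terminator: the kinetic enolate of 17 (LiN(iPr)2) is triflated (PhNTf2) to the enol triflate F12. Coupling with Me3SiCH2MgCl (Pd(PPh3)4) gives the allylsilane F13. The same silyl triflate cascade followed by methanolysis gives the exocyclic-methylene bicycle F14, and ozonolysis (O3, then Me2S) gives 20.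

**Step 18 (aldol union, with step 19).** Addition of the neopentyl-type enolate may stall or revert, and the aldehyde may be enolised instead. Fallback, sets out from 14 and 22 and returns at 26: 14 is converted into the iodide F15 (I2, PPh3, imidazole). The enolate of 22 (LiN(iPr)2, HMPA) is alkylated to the alkylated enone F16, in which the chain enters opposite the angular methyl. Re-enolisation and kinetic protonation on the open face (2,6-di-tert-butylphenol) give the C11 epimer F17. Hydrogenation (H2, Pd on carbon) of its C6=C7 bond gives 26.

**Step 11 (directed epoxidation).** Facial selectivity may be incomplete if the seven-membered ring holds the side chain away from the alkene, and the epoxy alcohol may cyclise to a tetrahydrofuran. Fallback, sets out from 13 and returns at 14: Shi epoxidation (KHSO5, buffered) with whichever antipode of the fructose-derived ketone is matched to the required face. For a trisubstituted alkene the chiral dioxirane, not the substrate, then decides the face, and the medium is basic.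

## Further compounds

F1 | step 9 | (4R)-4-{[tert-butyl(dimethyl)silyl]oxy}-4-methylcyclopent-2-en-1-one | C[C@]1(O[Si](C)(C)C(C)(C)C)C=CC(=O)C1
F2 | step 9 | aldol: 2-(2-hydroxypropan-2-yl)-3-ethenyl-4-methyl-4-silyloxycyclopentanone, ethenyl anti to the silyloxy group, C18 epimers | C[C@]1(O[Si](C)(C)C(C)(C)C)[C@H](C=C)C(C(C)(C)O)C(=O)C1
F3 | step 9 | isopropylidene ketone | C[C@]1(O[Si](C)(C)C(C)(C)C)[C@H](C=C)C(=C(C)C)C(=O)C1
F4 | step 9 | allylic alcohol (C19 epimers) | C[C@]1(O[Si](C)(C)C(C)(C)C)[C@H](C=C)C(=C(C)C)C(O)C1
F5 | step 9 | 4-(benzyloxy)butanoate ester of F4 | C[C@]1(O[Si](C)(C)C(C)(C)C)[C@H](C=C)C(=C(C)C)C(OC(=O)CCCOCc2ccccc2)C1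
F6 | step 9 | hydroxy ester (C24 2-hydroxyethyl) | C[C@]1(O[Si](C)(C)C(C)(C)C)[C@H](CCO)C(=C(C)C)C(OC(=O)CCCOCc2ccccc2)C1
F7 | step 9 | hydroxy acid after Ireland–Claisen rearrangement (C14 set, C18=C19) | C[C@]1(O[Si](C)(C)C(C)(C)C)[C@H](CCO)C(=CC1)C(C)(C)[C@@H](CCOCc2ccccc2)C(O)=O
F8 | step 9 | hydroxy methyl ketone | C[C@]1(O[Si](C)(C)C(C)(C)C)[C@H](CCO)C(=CC1)C(C)(C)[C@@H](CCOCc2ccccc2)C(C)=O
F9 | step 9 | keto aldehyde | C[C@]1(O[Si](C)(C)C(C)(C)C)[C@H](CC=O)C(=CC1)C(C)(C)[C@@H](CCOCc2ccccc2)C(C)=O
F10 | step 9 | saturated keto aldehyde (C18 cis to C24) | C[C@]1(O[Si](C)(C)C(C)(C)C)[C@H](CC=O)[C@@H](CC1)C(C)(C)[C@@H](CCOCc2ccccc2)C(C)=O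
F11 | step 5 | gem-dibromocyclopropyl carbinol, configured as 8 with bromine in place of the two C15 methyl groups | c1ccccc1COCC[C@@H]1C(Br)(Br)[C@@]1(C)[C@@H](C)O
F12 | step 15 | enol triflate of 17, (5R,6R,9R)-5,6:9,10-diepoxy-6,10-dimethylundec-1-en-2-yl trifluoromethanesulfonate | C=C(OS(=O)(=O)C(F)(F)F)CC[C@H]1O[C@]1(C)CC[C@H]1OC1(C)C
F13 | step 15 | allylsilane, {2-[(3R,4R,7R)-3,4:7,8-diepoxy-4,8-dimethylnonyl]prop-2-en-1-yl}trimethylsilane | C=C(C[Si](C)(C)C)CC[C@H]1O[C@]1(C)CC[C@H]1OC1(C)C
F14 | step 15 | (3R,5aR,9aR)-2,2,5a-trimethyl-7-methylidenedecahydro-1-benzoxepin-3-ol | CC1(C)O[C@@H]2CCC(=C)C[C@@]2(C)CC[C@H]1O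
F15 | step 18 | C12 iodide of 14 | ICC[C@@H]3C(C)(C)[C@@H]4CC[C@@](C)(O[Si](C)(C)C(C)(C)C)[C@@H]4C[C@@H]4O[C@@]43C
F16 | step 18 | alkylated enone, C11 chain trans to C31 | CC1(C)O[C@@H]2C=CC(=O)[C@@H](CC[C@@H]3C(C)(C)[C@@H]4CC[C@@](C)(O[Si](C)(C)C(C)(C)C)[C@@H]4C[C@@H]4O[C@@]43C)[C@@]2(C)CC[C@H]1O[Si](C)(C)C(C)(C)C
F17 | step 18 | C11 epimer of F16, chain cis to C31 (C11 R) | CC1(C)O[C@@H]2C=CC(=O)[C@H](CC[C@@H]3C(C)(C)[C@@H]4CC[C@@](C)(O[Si](C)(C)C(C)(C)C)[C@@H]4C[C@@H]4O[C@@]43C)[C@@]2(C)CC[C@H]1O[Si](C)(C)C(C)(C)C
F0 | step 11 | none | none
A1 | alternative 1 | tricyclic cis-fused γ-lactone on the oxepane–cyclohexane core | CC1(C)O[C@@H]2CC[C@]3(C)OC(=O)C[C@@H]3[C@@]2(C)CC[C@H]1O[Si](C)(C)C(C)(C)C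
A2 | alternative 2 | cis-hydrindanone tertiary alcohol | CC(C)(C)OC(=O)C[C@@H]1C(C)(C)[C@@H]2CC[C@@](C)(O)[C@@H]2CC1=O
A3 | alternative 3 | trans-fused oxepanol with exocyclic C8 methylene | CC1(C)O[C@@H]2CCC(=C)[C@H](CCOCc3ccccc3)[C@@]2(C)CC[C@@H]1O
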